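**Retrosynthetic overview**

1. Target ⇐ enol triflate 33 (triflate reduction, silyl removal) ⇐ bromo enone 21 + iodide 29: cuprate 1,4-addition anti to the C10 methyl sets C9, and triflation of the resulting enolate fixes the C7=C8 position; C13 comes from (R)-linalool.
2. 21 ⇐ ketone 14: the C3 carbonyl becomes the equatorial bromide (vinyl bromide, then MHAT hydrogenation) and the C7 silyl ether becomes the 8-methyl-8-en-7-one.
3. 14 ⇐ vinyl ketone 13 by closure of ring A through C1–C10: hydrogen-atom transfer to the C9=C10 alkene of ring B gives the tertiary C10 radical, which adds 6-endo to C1.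
4. Enabling feature: C10 is a methyl-bearing, fully substituted ring-fusion carbon lying 1,5 to C1 across ring A (C10–C5–C4–C3–C2–C1), and C3, the bromine-bearing carbon next to the C4 gem-dimethyl group, can be carried as a ketone that makes C1 the β-carbon of an enone.
5. 13 ⇐ (R)-carvone: ring B comes first, from the chiral pool; an Ireland–Claisen rearrangement of the cis-allylic isobutyrate 7 relays the C9–O stereocentre to C5, builds quaternary C4 and places the C9=C10 alkene; ring A is formed second.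

Key step: step 9

Assumption: atoms are numbered as in labdanes (C1–C20); the SMILES is read as a trans-decalin with the C3 bromine equatorial and cis to the C10 methyl and the C9 side chain trans to that methyl, absolute configuration (3R,5S,9S,10S,13R).

**Route**

Step 1
Reactants: 1 (R)-(−)-carvone
Product: 3 (1R)-4-methyl-5-oxocyclohex-3-en-1-yl acetate, via methoxy hydroperoxide 2 (not isolated)
Conditions: O3, CH2Cl2/MeOH, −78 °C; then Ac2O, Et3N, DMAP (cat.), −78 → 40 °C
Reagents that add atoms: ozone, O=[O+][O-]; methanol, CO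
Why: Ozonolysis in methanol cleaves only the electron-rich isopropenyl group (the enone alkene is deactivated), and acylation of the α-methoxy hydroperoxide triggers a Criegee rearrangement in which the ring carbon migrates to oxygen with retention, so the carvone stereocentre becomes the C7–O centre.

Step 2
Reactants: 3 (1R)-4-methyl-5-oxocyclohex-3-en-1-yl acetate
Product: 4 (5R)-5-hydroxy-2-methylcyclohex-2-en-1-one
Conditions: HCl (cat., 1.25 M in MeOH), MeOH, 0 °C → rt
Reagents that add atoms: none
Why: Acid-catalysed transesterification removes the acetate without the base that would eliminate the β-acyloxy ketone, and no stereocentre is touched.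

Step 3
Reactants: 4 (5R)-5-hydroxy-2-methylcyclohex-2-en-1-one
Product: 5 (5R)-5-[(tert-butyldimethylsilyl)oxy]-2-methylcyclohex-2-en-1-one
Conditions: TBSCl, imidazole, DMF, 0 °C → rt
Reagents that add atoms: tert-butyldimethylsilyl chloride, CC(C)(C)[Si](C)(C)Cl
Why: Silyl ether formation masks the future C7 carbonyl oxygen through the enolate, organometallic and radical steps.

Step 4
Reactants: 5 (5R)-5-[(tert-butyldimethylsilyl)oxy]-2-methylcyclohex-2-en-1-one
Product: 6 (1R,5R)-5-[(tert-butyldimethylsilyl)oxy]-2-methylcyclohex-2-en-1-ol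
Conditions: NaBH4, CeCl3·7H2O, MeOH, −78 °C
Reagents that add atoms: none
Why: Luche 1,2-reduction with axial hydride delivery to the enone, the silyloxy group being pseudo-equatorial, should give the cis-1,3 allylic alcohol (as carvone gives cis-carveol), which sets the C9–O centre that is later relayed to C5.

Step 5
Reactants: 6 (1R,5R)-5-[(tert-butyldimethylsilyl)oxy]-2-methylcyclohex-2-en-1-ol
Product: 7 (1R,5R)-5-[(tert-butyldimethylsilyl)oxy]-2-methylcyclohex-2-en-1-yl 2-methylpropanoate
Conditions: i-PrCOCl, pyridine, DMAP (cat.), CH2Cl2, 0 °C → rt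
Reagents that add atoms: 2-methylpropanoyl chloride, CC(C)C(Cl)=O
Why: DMAP-catalysed acylation gives the allylic isobutyrate for the ester-enolate Claisen step with retention at the carbinol carbon.

Step 6
Reactants: 7 (1R,5R)-5-[(tert-butyldimethylsilyl)oxy]-2-methylcyclohex-2-en-1-yl 2-methylpropanoate
Product: 10 2-[(1S,5S)-5-[(tert-butyldimethylsilyl)oxy]-2-methylcyclohex-2-en-1-yl]-2-methylpropanoic acid, via silyl ketene acetal 8 (not isolated), via trimethylsilyl ester 9 (not isolated)
Conditions: LDA, THF, −78 °C; TMSCl, −78 → 65 °C; then cold 1 M HCl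
Reagents that add atoms: none
Why: The Ireland–Claisen [3,3]-sigmatropic rearrangement is suprafacial across the cyclohexenyl allyl unit, so the C5–C4 bond forms on the face from which the C9–O bond leaves, which transfers the carbinol configuration to C5, creates the quaternary gem-dimethyl carbon C4 and moves the alkene to C9=C10.

Step 7
Reactants: 10 2-[(1S,5S)-5-[(tert-butyldimethylsilyl)oxy]-2-methylcyclohex-2-en-1-yl]-2-methylpropanoic acid
Product: 12 2-[(1S,5S)-5-[(tert-butyldimethylsilyl)oxy]-2-methylcyclohex-2-en-1-yl]-N-methoxy-N,2-dimethylpropanamide, via acid chloride 11 (not isolated)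
Conditions: 1-chloro-N,N,2-trimethylprop-1-en-1-amine, CH2Cl2, 0 °C; then MeNHOMe·HCl, Et3N, 0 °C → rt
Reagents that add atoms: N,O-dimethylhydroxylamine hydrochloride, CNOC.Cl
Why: Neutral acid chloride formation with the α-chloroenamine avoids acid that could lactonise the γ,δ-unsaturated acid, and acylation of the hydroxylamine gives the Weinreb amide.

Step 8
Reactants: 12 2-[(1S,5S)-5-[(tert-butyldimethylsilyl)oxy]-2-methylcyclohex-2-en-1-yl]-N-methoxy-N,2-dimethylpropanamide
Product: 13 4-[(1S,5S)-5-[(tert-butyldimethylsilyl)oxy]-2-methylcyclohex-2-en-1-yl]-4-methylpent-1-en-3-one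
Conditions: CH2=CHMgBr, THF, 0 °C → rt; inverse quench into cold aq. NH4Cl
Reagents that add atoms: vinylmagnesium bromide, C=C[Mg]Br
Why: In the Weinreb ketone synthesis the chelated tetrahedral adduct stops at mono-addition and releases the non-enolisable vinyl ketone only on work-up.

Step 9
Reactants: 13 4-[(1S,5S)-5-[(tert-butyldimethylsilyl)oxy]-2-methylcyclohex-2-en-1-yl]-4-methylpent-1-en-3-one
Product: 14 (4aR,7S,8aS)-7-[(tert-butyldimethylsilyl)oxy]-1,1,4a-trimethyloctahydronaphthalen-2(1H)-one
Conditions: Fe(acac)3 (0.3 equiv), PhSiH3, EtOH/(CH2OH)2, 60 °C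
Reagents that add atoms: none
Why: An iron hydride formed from Fe(acac)3 and PhSiH3 transfers a hydrogen atom to C9 of the trisubstituted ring B alkene (Markovnikov MHAT), the resulting tertiary C10 radical adds to the terminal carbon C1 of the tethered vinyl ketone, and the α-keto radical at C2 is then reduced and protonated. The closest known reaction type is the iron-mediated reductive olefin–enone coupling (MHAT-initiated Giese reaction), including its intramolecular and polyene variants that build decalins with quaternary carbons. Ring A closes in the 6-endo-trig mode, favoured over 5-exo because the nucleophilic tertiary radical attacks the unsubstituted β-carbon of the enone while the alternative is polarity-mismatched and hindered by the C4 gem-dimethyl group. The new quaternary stereocentre C10 is controlled by C5: in the chair-like transition state the C5 side chain and the cis-1,3 C7 silyloxy group are both equatorial on ring B and the C1–C10 bond forms equatorially, which should give the trans-decalin with an axial C10 methyl, as in radical polyene cyclisations. The step needs hydrogen-atom transfer to the electron-rich alkene in preference to the enone, which the electrophilic character of the metal hydride should secure, and trans rather than cis ring fusion, which the equatorial lock of ring B should secure.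

Step 10
Reactants: 14 (4aR,7S,8aS)-7-[(tert-butyldimethylsilyl)oxy]-1,1,4a-trimethyloctahydronaphthalen-2(1H)-one
Product: 15 {[(2S,4aR,8aS)-7-bromo-4a,8,8-trimethyl-1,2,3,4,4a,5,8,8a-octahydronaphthalen-2-yl]oxy}(tert-butyl)dimethylsilane
Conditions: P(OPh)3, Br2, CH2Cl2, −60 °C; then Et3N and 14, −60 °C → reflux
Reagents that add atoms: bromine, BrBr
Why: Vinyl bromide formation from an enolisable ketone with triphenyl phosphite dibromide and base gives a single regioisomer (C2=C3) because only C2 carries α-hydrogens, and the amine-buffered medium should spare the secondary silyl ether.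

Step 11
Reactants: 15 {[(2S,4aR,8aS)-7-bromo-4a,8,8-trimethyl-1,2,3,4,4a,5,8,8a-octahydronaphthalen-2-yl]oxy}(tert-butyl)dimethylsilane
Product: 16 {[(2S,4aR,7R,8aS)-7-bromo-4a,8,8-trimethyldecahydronaphthalen-2-yl]oxy}(tert-butyl)dimethylsilane
Conditions: Mn(dpm)3 (10 mol%), PhSiH3, t-BuOOH, i-PrOH, 22 °C
Reagents that add atoms: none
Why: In this MHAT hydrogenation of a haloalkene, hydrogen-atom transfer to C2 gives the α-bromo radical at C3, which should accept the second hydrogen axially from the face anti to the axial C4 methyl, giving the thermodynamically preferred equatorial bromide cis to the C10 methyl without hydrodehalogenation.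

Step 12
Reactants: 16 {[(2S,4aR,7R,8aS)-7-bromo-4a,8,8-trimethyldecahydronaphthalen-2-yl]oxy}(tert-butyl)dimethylsilane
Product: 17 (2S,4aR,7R,8aS)-7-bromo-4a,8,8-trimethyldecahydronaphthalen-2-ol
Conditions: TBAF, THF, 0 °C → rt
Reagents that add atoms: none
Why: Fluoride-mediated desilylation should leave the equatorial bromide intact because it has no anti-periplanar hydrogen for E2 and sits at a neopentyl-type carbon.

Step 13
Reactants: 17 (2S,4aR,7R,8aS)-7-bromo-4a,8,8-trimethyldecahydronaphthalen-2-ol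
Product: 18 (4aR,7R,8aS)-7-bromo-4a,8,8-trimethyloctahydronaphthalen-2(1H)-one
Conditions: Dess–Martin periodinane, CH2Cl2, rt
Reagents that add atoms: none
Why: Dess–Martin oxidation converts the secondary alcohol into the C7 ketone under neutral conditions that do not touch the alkyl bromide.

Step 14
Reactants: 18 (4aR,7R,8aS)-7-bromo-4a,8,8-trimethyloctahydronaphthalen-2(1H)-one
Product: 19 (4aS,7R,8aS)-7-bromo-4a,8,8-trimethyl-4a,5,6,7,8,8a-hexahydronaphthalen-2(1H)-one
Conditions: IBX, DMSO/PhF, 70 °C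
Reagents that add atoms: none
Why: IBX dehydrogenation proceeds through the more stable enol directed away from the ring fusion (towards C8, as trans-fused 3-keto steroids give 1-en-3-ones), which should place the double bond at C8=C9.

Step 15
Reactants: 19 (4aS,7R,8aS)-7-bromo-4a,8,8-trimethyl-4a,5,6,7,8,8a-hexahydronaphthalen-2(1H)-one
Product: 20 (4aR,7R,8aS)-7-bromo-3-iodo-4a,8,8-trimethyl-4a,5,6,7,8,8a-hexahydronaphthalen-2(1H)-one
Conditions: I2, pyridine, CH2Cl2, rt
Reagents that add atoms: iodine, II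
Why: α-Iodination of the enone by the pyridine-mediated addition–elimination (Baylis–Hillman-type) mechanism places iodine only on C8.

Step 16
Reactants: 20 (4aR,7R,8aS)-7-bromo-3-iodo-4a,8,8-trimethyl-4a,5,6,7,8,8a-hexahydronaphthalen-2(1H)-one
Product: 21 (4aS,7R,8aS)-7-bromo-3,4a,8,8-tetramethyl-4a,5,6,7,8,8a-hexahydronaphthalen-2(1H)-one
Conditions: Me4Sn, Pd2(dba)3 (5 mol%), AsPh3, CuI (cat.), NMP, 80 °C
Reagents that add atoms: tetramethylstannane, C[Sn](C)(C)C
Why: Stille coupling of the α-iodoenone installs the C8 methyl, and the arsine-ligated palladium catalyst should not insert into the unactivated secondary C–Br bond.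

Step 17
Reactants: 22 (R)-(−)-linalool
Product: 23 triethyl{[(3R)-3,7-dimethylocta-1,6-dien-3-yl]oxy}silane
Conditions: Et3SiOTf, 2,6-lutidine, CH2Cl2, −78 → 0 °C
Reagents that add atoms: triethylsilyl trifluoromethanesulfonate, CC[Si](CC)(CC)OS(=O)(=O)C(F)(F)F
Why: Silylation of the tertiary allylic alcohol with the silyl triflate protects C13–OH without touching its configuration.

Step 18
Reactants: 23 triethyl{[(3R)-3,7-dimethylocta-1,6-dien-3-yl]oxy}silane
Product: 25 (4R)-4-methyl-4-[(triethylsilyl)oxy]hex-5-enal, via ozonide 24 (not isolated)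
Conditions: O3, CH2Cl2, −78 °C (Sudan Red 7B end point); then PPh3, −78 °C → rt
Reagents that add atoms: ozone, O=[O+][O-]
Why: Ozonolysis with an indicator end point cleaves the electron-rich trisubstituted alkene in preference to the vinyl group, and phosphine reduction of the ozonide gives the aldehyde.

Step 19
Reactants: 25 (4R)-4-methyl-4-[(triethylsilyl)oxy]hex-5-enal
Product: 26 triethyl{[(3R,5Z)-3-methyl-6-[(trimethylsilyl)oxy]hexa-1,5-dien-3-yl]oxy}silane
Conditions: Me3SiOTf, Et3N, CH2Cl2, 0 °C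
Reagents that add atoms: trimethylsilyl trifluoromethanesulfonate, C[Si](C)(C)OS(=O)(=O)C(F)(F)F
Why: Soft enolisation gives the silyl enol ether of the aldehyde (mainly Z expected; both geometries converge in the next step).

Step 20
Reactants: 26 triethyl{[(3R,5Z)-3-methyl-6-[(trimethylsilyl)oxy]hexa-1,5-dien-3-yl]oxy}silane
Product: 28 (3R)-3-methyl-3-[(triethylsilyl)oxy]pent-4-en-1-ol, via aldehyde 27 (not isolated)
Conditions: O3, CH2Cl2/MeOH, −78 °C (Sudan Red 7B end point); then NaBH4, −78 → 0 °C
Reagents that add atoms: ozone, O=[O+][O-]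
Why: Ozonolysis of the electron-rich enol ether, much faster than that of the vinyl group, removes one carbon, and in situ borohydride reduction gives the primary alcohol that carries C11.

Step 21
Reactants: 28 (3R)-3-methyl-3-[(triethylsilyl)oxy]pent-4-en-1-ol
Product: 29 triethyl{[(3R)-5-iodo-3-methylpent-1-en-3-yl]oxy}silane
Conditions: I2, PPh3, imidazole, CH2Cl2, 0 °C
Reagents that add atoms: iodine, II
Why: Appel-type iodination converts the primary alcohol into the iodide under buffered conditions that spare the tertiary silyl ether.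

Step 22
Reactants: 21 (4aS,7R,8aS)-7-bromo-3,4a,8,8-tetramethyl-4a,5,6,7,8,8a-hexahydronaphthalen-2(1H)-one; 29 triethyl{[(3R)-5-iodo-3-methylpent-1-en-3-yl]oxy}silane
Product: 33 (4R,4aS,7R,8aS)-7-bromo-3,4a,8,8-tetramethyl-4-[(3R)-3-methyl-3-[(triethylsilyl)oxy]pent-4-en-1-yl]-1,4,4a,5,6,7,8,8a-octahydronaphthalen-2-yl trifluoromethanesulfonate, via alkyllithium 30 (not isolated), via lithium dialkylcuprate 31 (not isolated), via lithium enolate 32 (not isolated)
Conditions: 29 (2.2 equiv), t-BuLi (4.4 equiv), Et2O, −78 °C; CuI (1.1 equiv), −40 °C; 21, −78 → −20 °C; then PhNTf2, THF, −78 °C → rt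
Reagents that add atoms: N-phenylbis(trifluoromethanesulfonimide), O=S(=O)(N(c1ccccc1)S(=O)(=O)C(F)(F)F)C(F)(F)F
Why: Conjugate addition of the Gilman cuprate should occur axially at C9 on the face anti to the axial C10 methyl (as in 1α-alkylation of steroidal 1-en-3-ones), setting the side chain trans to that methyl, and triflation of the regiodefined enolate fixes the later C7=C8 alkene position.

Step 23
Reactants: 33 (4R,4aS,7R,8aS)-7-bromo-3,4a,8,8-tetramethyl-4-[(3R)-3-methyl-3-[(triethylsilyl)oxy]pent-4-en-1-yl]-1,4,4a,5,6,7,8,8a-octahydronaphthalen-2-yl trifluoromethanesulfonate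
Product: 34 {[(3R)-5-[(1S,4aS,6R,8aS)-6-bromo-2,5,5,8a-tetramethyl-1,4,4a,5,6,7,8,8a-octahydronaphthalen-1-yl]-3-methylpent-1-en-3-yl]oxy}triethylsilane
Conditions: Pd(OAc)2 (5 mol%), PPh3, HCO2H, Bu3N, DMF, 60 °C
Reagents that add atoms: none
Why: Palladium-catalysed formate reduction of the enol triflate (oxidative addition, formate decarboxylation, reductive elimination) replaces OTf by H at C7 without moving the alkene or touching the secondary alkyl bromide or the vinyl group.

Step 24
Reactants: 34 {[(3R)-5-[(1S,4aS,6R,8aS)-6-bromo-2,5,5,8a-tetramethyl-1,4,4a,5,6,7,8,8a-octahydronaphthalen-1-yl]-3-methylpent-1-en-3-yl]oxy}triethylsilane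
Product: 35 (3R)-5-[(1S,4aS,6R,8aS)-6-bromo-2,5,5,8a-tetramethyl-1,4,4a,5,6,7,8,8a-octahydronaphthalen-1-yl]-3-methylpent-1-en-3-ol
Conditions: TBAF, THF, 0 °C → rt
Reagents that add atoms: none
Why: Fluoride cleavage of the tertiary triethylsilyl ether avoids the acid that would ionise the tertiary allylic alcohol and should release the target.

**Compound list**

1 | (R)-(−)-carvone, (5R)-2-methyl-5-(prop-1-en-2-yl)cyclohex-2-en-1-one | CC1=CC[C@H](CC1=O)C(C)=C | starting material
2 | (5R)-5-(1-hydroperoxy-1-methoxyethyl)-2-methylcyclohex-2-en-1-one (epimers at the peroxy carbon) | CC1=CC[C@H](CC1=O)C(C)(OC)OO | intermediate (not isolated)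
3 | (1R)-4-methyl-5-oxocyclohex-3-en-1-yl acetate | CC1=CC[C@H](CC1=O)OC(C)=O | intermediate
4 | (5R)-5-hydroxy-2-methylcyclohex-2-en-1-one | CC1=CC[C@H](CC1=O)O | intermediate
5 | (5R)-5-[(tert-butyldimethylsilyl)oxy]-2-methylcyclohex-2-en-1-one | CC1=CC[C@H](CC1=O)O[Si](C)(C)C(C)(C)C | intermediate
6 | (1R,5R)-5-[(tert-butyldimethylsilyl)oxy]-2-methylcyclohex-2-en-1-ol (cis) | CC1=CC[C@H](C[C@H]1O)O[Si](C)(C)C(C)(C)C | intermediate
7 | (1R,5R)-5-[(tert-butyldimethylsilyl)oxy]-2-methylcyclohex-2-en-1-yl 2-methylpropanoate | CC1=CC[C@H](C[C@H]1OC(=O)C(C)C)O[Si](C)(C)C(C)(C)C | intermediate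
8 | tert-butyldimethyl{[(1R,5R)-4-methyl-5-{[2-methyl-1-(trimethylsilyloxy)prop-1-en-1-yl]oxy}cyclohex-3-en-1-yl]oxy}silane | CC1=CC[C@H](C[C@H]1OC(O[Si](C)(C)C)=C(C)C)O[Si](C)(C)C(C)(C)C | intermediate (not isolated)
9 | trimethylsilyl 2-[(1S,5S)-5-[(tert-butyldimethylsilyl)oxy]-2-methylcyclohex-2-en-1-yl]-2-methylpropanoate | CC1=CC[C@H](O[Si](C)(C)C(C)(C)C)C[C@@H]1C(C)(C)C(=O)O[Si](C)(C)C | intermediate (not isolated)
10 | 2-[(1S,5S)-5-[(tert-butyldimethylsilyl)oxy]-2-methylcyclohex-2-en-1-yl]-2-methylpropanoic acid | CC1=CC[C@H](O[Si](C)(C)C(C)(C)C)C[C@@H]1C(C)(C)C(O)=O | intermediate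
11 | 2-[(1S,5S)-5-[(tert-butyldimethylsilyl)oxy]-2-methylcyclohex-2-en-1-yl]-2-methylpropanoyl chloride | CC1=CC[C@H](O[Si](C)(C)C(C)(C)C)C[C@@H]1C(C)(C)C(Cl)=O | intermediate (not isolated)
12 | 2-[(1S,5S)-5-[(tert-butyldimethylsilyl)oxy]-2-methylcyclohex-2-en-1-yl]-N-methoxy-N,2-dimethylpropanamide | CC1=CC[C@H](O[Si](C)(C)C(C)(C)C)C[C@@H]1C(C)(C)C(=O)N(C)OC | intermediate
13 | 4-[(1S,5S)-5-[(tert-butyldimethylsilyl)oxy]-2-methylcyclohex-2-en-1-yl]-4-methylpent-1-en-3-one | CC1=CC[C@H](O[Si](C)(C)C(C)(C)C)C[C@@H]1C(C)(C)C(=O)C=C | intermediate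
14 | (4aR,7S,8aS)-7-[(tert-butyldimethylsilyl)oxy]-1,1,4a-trimethyloctahydronaphthalen-2(1H)-one (trans-fused) | C1C[C@H](O[Si](C)(C)C(C)(C)C)C[C@@H]2C(C)(C)C(=O)CC[C@]21C | intermediate
15 | {[(2S,4aR,8aS)-7-bromo-4a,8,8-trimethyl-1,2,3,4,4a,5,8,8a-octahydronaphthalen-2-yl]oxy}(tert-butyl)dimethylsilane | C1C[C@H](O[Si](C)(C)C(C)(C)C)C[C@@H]2C(C)(C)C(Br)=CC[C@]21C | intermediate
16 | {[(2S,4aR,7R,8aS)-7-bromo-4a,8,8-trimethyldecahydronaphthalen-2-yl]oxy}(tert-butyl)dimethylsilane | C1C[C@H](O[Si](C)(C)C(C)(C)C)C[C@@H]2C(C)(C)[C@H](Br)CC[C@]21C | intermediate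
17 | (2S,4aR,7R,8aS)-7-bromo-4a,8,8-trimethyldecahydronaphthalen-2-ol | C1C[C@H](O)C[C@@H]2C(C)(C)[C@H](Br)CC[C@]21C | intermediate
18 | (4aR,7R,8aS)-7-bromo-4a,8,8-trimethyloctahydronaphthalen-2(1H)-one | C1CC(=O)C[C@@H]2C(C)(C)[C@H](Br)CC[C@]21C | intermediate
19 | (4aS,7R,8aS)-7-bromo-4a,8,8-trimethyl-4a,5,6,7,8,8a-hexahydronaphthalen-2(1H)-one | C1=CC(=O)C[C@@H]2C(C)(C)[C@H](Br)CC[C@]21C | intermediate
20 | (4aR,7R,8aS)-7-bromo-3-iodo-4a,8,8-trimethyl-4a,5,6,7,8,8a-hexahydronaphthalen-2(1H)-one | C1=C(I)C(=O)C[C@@H]2C(C)(C)[C@H](Br)CC[C@]21C | intermediate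
21 | (4aS,7R,8aS)-7-bromo-3,4a,8,8-tetramethyl-4a,5,6,7,8,8a-hexahydronaphthalen-2(1H)-one | C1=C(C)C(=O)C[C@@H]2C(C)(C)[C@H](Br)CC[C@]21C | intermediate
22 | (R)-(−)-linalool, (3R)-3,7-dimethylocta-1,6-dien-3-ol | C=C[C@](C)(O)CCC=C(C)C | starting material
23 | triethyl{[(3R)-3,7-dimethylocta-1,6-dien-3-yl]oxy}silane | C=C[C@](C)(O[Si](CC)(CC)CC)CCC=C(C)C | intermediate
24 | triethyl{[(3R)-5-(5,5-dimethyl-1,2,4-trioxolan-3-yl)-3-methylpent-1-en-3-yl]oxy}silane (epimers at the trioxolane carbon) | C=C[C@](C)(O[Si](CC)(CC)CC)CCC1OOC(C)(C)O1 | intermediate (not isolated)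
25 | (4R)-4-methyl-4-[(triethylsilyl)oxy]hex-5-enal | C=C[C@](C)(O[Si](CC)(CC)CC)CCC=O | intermediate
26 | triethyl{[(3R,5Z)-3-methyl-6-[(trimethylsilyl)oxy]hexa-1,5-dien-3-yl]oxy}silane | C=C[C@](C)(O[Si](CC)(CC)CC)C/C=C\O[Si](C)(C)C | intermediate
27 | (3R)-3-methyl-3-[(triethylsilyl)oxy]pent-4-enal | C=C[C@](C)(O[Si](CC)(CC)CC)CC=O | intermediate (not isolated)
28 | (3R)-3-methyl-3-[(triethylsilyl)oxy]pent-4-en-1-ol | C=C[C@](C)(O[Si](CC)(CC)CC)CCO | intermediate
29 | triethyl{[(3R)-5-iodo-3-methylpent-1-en-3-yl]oxy}silane | C=C[C@](C)(O[Si](CC)(CC)CC)CCI | intermediate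
30 | [(3R)-3-methyl-3-[(triethylsilyl)oxy]pent-4-en-1-yl]lithium | C=C[C@](C)(O[Si](CC)(CC)CC)CC[Li] | intermediate (not isolated)
31 | lithium bis[(3R)-3-methyl-3-[(triethylsilyl)oxy]pent-4-en-1-yl]cuprate | [Li+].C=C[C@](C)(O[Si](CC)(CC)CC)CC[Cu-]CC[C@@](C)(O[Si](CC)(CC)CC)C=C | intermediate (not isolated)
32 | lithium (4R,4aS,7R,8aS)-7-bromo-3,4a,8,8-tetramethyl-4-[(3R)-3-methyl-3-[(triethylsilyl)oxy]pent-4-en-1-yl]-1,4,4a,5,6,7,8,8a-octahydronaphthalen-2-olate | C=C[C@](C)(O[Si](CC)(CC)CC)CC[C@H]1C(C)=C(O[Li])C[C@@H]2C(C)(C)[C@H](Br)CC[C@]21C | intermediate (not isolated)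
33 | (4R,4aS,7R,8aS)-7-bromo-3,4a,8,8-tetramethyl-4-[(3R)-3-methyl-3-[(triethylsilyl)oxy]pent-4-en-1-yl]-1,4,4a,5,6,7,8,8a-octahydronaphthalen-2-yl trifluoromethanesulfonate | C=C[C@](C)(O[Si](CC)(CC)CC)CC[C@H]1C(C)=C(OS(=O)(=O)C(F)(F)F)C[C@@H]2C(C)(C)[C@H](Br)CC[C@]21C | intermediate
34 | {[(3R)-5-[(1S,4aS,6R,8aS)-6-bromo-2,5,5,8a-tetramethyl-1,4,4a,5,6,7,8,8a-octahydronaphthalen-1-yl]-3-methylpent-1-en-3-yl]oxy}triethylsilane | C=C[C@](C)(O[Si](CC)(CC)CC)CC[C@H]1C(C)=CC[C@@H]2C(C)(C)[C@H](Br)CC[C@]21C | intermediate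
35 | (3R)-5-[(1S,4aS,6R,8aS)-6-bromo-2,5,5,8a-tetramethyl-1,4,4a,5,6,7,8,8a-octahydronaphthalen-1-yl]-3-methylpent-1-en-3-ol | C=C[C@](C)(O)CC[C@H]1C(C)=CC[C@@H]2C(C)(C)[C@H](Br)CC[C@]21C | target

**Step count and risks**

Total step count: 24. Longest linear sequence: 19 steps (steps 1–16 and 22–24); the side-chain iodide 29 is made in 5 steps (17–21).

Steps most likely to fail:

1. Step 9 (key cyclisation). What may go wrong: hydrogen-atom transfer to, or metal-hydride reduction and oligomerisation of, the vinyl ketone before the C10 radical is formed, and incomplete trans selectivity at the ring fusion. Fallback: the radical is generated without any metal hydride in the presence of the enone. The fallback sets out from Weinreb amide 12. Cobalt-catalysed Markovnikov hydrochlorination of the ring alkene (Co(BF4)2·6H2O with a salen-type ligand, TsCl, PhSiH3, t-BuOOH, EtOH) should give 2-[(1R,5S)-5-[(tert-butyldimethylsilyl)oxy]-2-chloro-2-methylcyclohexyl]-N-methoxy-N,2-dimethylpropanamide F1. Vinylmagnesium bromide should convert it into 4-[(1R,5S)-5-[(tert-butyldimethylsilyl)oxy]-2-chloro-2-methylcyclohexyl]-4-methylpent-1-en-3-one F2. Slow addition of Bu3SnH with AIBN in benzene at 80 °C should abstract the tertiary chlorine and drive the same 6-endo Giese cyclisation, returning to ketone 14.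

2. Step 11 (hydrogenation of the vinyl bromide). What may go wrong: loss of bromine (hydrogen-atom transfer at C3 followed by β-scission, or over-reduction) and poor facial selectivity in the second hydrogen transfer. Fallback: the bromide is made by mono-reduction of a geminal dibromide. The fallback sets out from ketone 14. Hydrazine hydrate in ethanol should give the hydrazone of ketone 14 F3. Oxidation with CuBr2 and Et3N in methanol should give {[(2S,4aR,8aS)-7,7-dibromo-4a,8,8-trimethyldecahydronaphthalen-2-yl]oxy}(tert-butyl)dimethylsilane F4. One equivalent of Bu3SnH (Et3B/air, toluene, −78 °C) should remove one bromine; the α-bromo radical should take hydrogen axially from the less hindered face, leaving bromine equatorial, and the sequence returns to bromide 16.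

3. Step 22 (cuprate addition and triflation). What may go wrong: sluggish 1,4-addition to the neopentyl β-carbon of the α-methyl enone, and loss of the enolate regiochemistry before triflation. Fallback: the C9–C11 bond is made by radical conjugate addition and the triflate in a separate step. The fallback sets out from enone 21 and iodide 29. Zinc–copper couple Zn(Cu) in aqueous ethanol under sonication should add the primary radical from 29 to C9, again anti to the C10 methyl, giving (4S,4aS,7R,8aS)-7-bromo-3,4a,8,8-tetramethyl-4-[(3R)-3-methyl-3-[(triethylsilyl)oxy]pent-4-en-1-yl]octahydronaphthalen-2(1H)-one F5. Thermodynamic enol triflate formation with Tf2O and 2,6-di-tert-butyl-4-methylpyridine in CH2Cl2 should favour the more substituted enol directed away from the ring fusion and returns to triflate 33.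

Further compounds
F1 | step 9 | 2-[(1R,5S)-5-[(tert-butyldimethylsilyl)oxy]-2-chloro-2-methylcyclohexyl]-N-methoxy-N,2-dimethylpropanamide (C-2 epimers) | CC1(Cl)CC[C@H](O[Si](C)(C)C(C)(C)C)C[C@@H]1C(C)(C)C(=O)N(C)OC
F2 | step 9 | 4-[(1R,5S)-5-[(tert-butyldimethylsilyl)oxy]-2-chloro-2-methylcyclohexyl]-4-methylpent-1-en-3-one (C-2 epimers) | CC1(Cl)CC[C@H](O[Si](C)(C)C(C)(C)C)C[C@@H]1C(C)(C)C(=O)C=C
F3 | step 11 | hydrazone of ketone 14 (ring configuration as in 14) | C1C[C@H](O[Si](C)(C)C(C)(C)C)C[C@@H]2C(C)(C)C(=NN)CC[C@]21C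
F4 | step 11 | {[(2S,4aR,8aS)-7,7-dibromo-4a,8,8-trimethyldecahydronaphthalen-2-yl]oxy}(tert-butyl)dimethylsilane | C1C[C@H](O[Si](C)(C)C(C)(C)C)C[C@@H]2C(C)(C)C(Br)(Br)CC[C@]21C
F5 | step 22 | (4S,4aS,7R,8aS)-7-bromo-3,4a,8,8-tetramethyl-4-[(3R)-3-methyl-3-[(triethylsilyl)oxy]pent-4-en-1-yl]octahydronaphthalen-2(1H)-one (C-3 epimers) | C=C[C@](C)(O[Si](CC)(CC)CC)CC[C@H]1C(C)C(=O)C[C@@H]2C(C)(C)[C@H](Br)CC[C@]21C
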